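**Retrosynthetic overview**
1. The target is 4'''-O-methylagathisflavone: C6 of an apigenin unit bonded to C8 of an acacetin unit. Both chromone ring systems (rings A, B and C of each half) are bought intact as apigenin and acacetin, so no ring is built.
2. The only skeletal disconnection is the C6–C8 biaryl bond, which joins two phloroglucinol-type carbons that are both innately nucleophilic.
3. Polarity inversion: C8 of the acacetin half is turned into an aryl-cation equivalent (an aryllead triacetate, by direct C–H plumbation). The 5-OH of the apigenin half binds lead and steers ligand coupling to its only free ortho carbon, C6.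
4. Protection uses benzyl ethers only: 7,4' on apigenin (chelated 5-OH left free) and 5,7 on acacetin. The methyl ether is native to acacetin.
5. End game: one global hydrogenolysis.

Assumption: the SMILES carries no stereodescriptor and the molecule has no stereocentre, so the hindered biaryl axis is taken as unspecified and is formed without control (racemic).

Step 1
Reactants: 1 apigenin
Product: 2 7-(benzyloxy)-2-[4-(benzyloxy)phenyl]-5-hydroxy-4H-chromen-4-one (7,4'-di-O-benzylapigenin)
Conditions: BnBr (2.2 equiv), K2CO3 (2.5 equiv), DMF, rt to 40 °C, 12 h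
Reagents that add atoms: benzyl bromide, BrCc1ccccc1
Why: Williamson ether synthesis in which the acidic 7-OH and 4'-OH are alkylated while the 5-OH, locked in a hydrogen bond to the C4 carbonyl, stays free under mild carbonate conditions; no stereo element is formed.

Step 2
Reactants: 3 acacetin
Product: 4 5,7-bis(benzyloxy)-2-(4-methoxyphenyl)-4H-chromen-4-one (5,7-di-O-benzylacacetin)
Conditions: BnBr (3.5 equiv), K2CO3 (5 equiv), Bu4NI (10 mol %), DMF, 80 °C, 16 h
Reagents that add atoms: benzyl bromide, BrCc1ccccc1
Why: exhaustive Williamson etherification, where excess halide, iodide catalysis and heat overcome the chelation of the 5-OH, as in the routine perbenzylation of 5-hydroxyflavones; no stereo element is formed.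

Step 3
Reactants: 4 5,7-di-O-benzylacacetin; 2 7,4'-di-O-benzylapigenin
Product: 6 8-{7-(benzyloxy)-2-[4-(benzyloxy)phenyl]-5-hydroxy-4-oxo-4H-chromen-6-yl}-5,7-bis(benzyloxy)-2-(4-methoxyphenyl)-4H-chromen-4-one (tetra-O-benzyl biflavone), via aryllead triacetate 5 (not isolated)
Conditions: 4 (1.3 equiv), Pb(OAc)4 (1.2 equiv), CHCl3, 40 °C, 2 h; then 2 (1.0 equiv), pyridine (5 equiv), CHCl3, 60 °C, 12 h
Reagents that add atoms: none
Why: Proposed new method: tetravalent lead in Pb(OAc)4 should plumbate the most electron-rich C–H of 4 (C8 of ring A, the site at which 5,7-dialkoxyflavones are halogenated), as in the direct plumbation of polymethoxybenzenes, which turns this innately nucleophilic carbon into an aryl-cation equivalent; the 5-oxygen of 2 then replaces an acetate on lead and the aryl group is delivered intramolecularly by ligand coupling, with loss of divalent lead as Pb(OAc)2, to C6, the only hydrogen-bearing ortho carbon (C4a is a blocked ring-fusion carbon), after which the dienone re-aromatises to the chelated phenol; the closest known reaction is the Pinhey ortho-arylation of electron-rich phenols and β-dicarbonyl enols with 2,4,6-trimethoxyphenyllead triacetate generated in situ, which tolerates two ortho substituents on each partner; the tetra-ortho-substituted axis forms without control, matching the unspecified target.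

Step 4
Reactants: 6 tetra-O-benzyl biflavone
Product: 7 8-[5,7-dihydroxy-2-(4-hydroxyphenyl)-4-oxo-4H-chromen-6-yl]-5,7-dihydroxy-2-(4-methoxyphenyl)-4H-chromen-4-one (target, CNP0310322.0)
Conditions: H2 (1 atm), Pd/C (10 wt % Pd on carbon), THF–MeOH 1:1, rt, 6 h
Reagents that add atoms: none
Why: catalytic hydrogenolysis cleaves the four benzyl aryl ethers while the aryl methyl ether and the conjugated chromone C2=C3 bonds are inert at 1 atm and room temperature; no stereo element is touched.

**Compound list**
1 | apigenin, 5,7-dihydroxy-2-(4-hydroxyphenyl)-4H-chromen-4-one | O=c1cc(-c2ccc(O)cc2)oc2cc(O)cc(O)c12 | starting material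
2 | 7-(benzyloxy)-2-[4-(benzyloxy)phenyl]-5-hydroxy-4H-chromen-4-one | O=c1cc(-c2ccc(OCc3ccccc3)cc2)oc2cc(OCc3ccccc3)cc(O)c12 | intermediate
3 | acacetin, 5,7-dihydroxy-2-(4-methoxyphenyl)-4H-chromen-4-one | COc1ccc(-c2cc(=O)c3c(O)cc(O)cc3o2)cc1 | starting material
4 | 5,7-bis(benzyloxy)-2-(4-methoxyphenyl)-4H-chromen-4-one | COc1ccc(-c2cc(=O)c3c(OCc4ccccc4)cc(OCc4ccccc4)cc3o2)cc1 | intermediate
5 | [5,7-bis(benzyloxy)-2-(4-methoxyphenyl)-4-oxo-4H-chromen-8-yl]lead triacetate | COc1ccc(-c2cc(=O)c3c(OCc4ccccc4)cc(OCc4ccccc4)c([Pb](OC(C)=O)(OC(C)=O)OC(C)=O)c3o2)cc1 | intermediate (not isolated)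
6 | 8-{7-(benzyloxy)-2-[4-(benzyloxy)phenyl]-5-hydroxy-4-oxo-4H-chromen-6-yl}-5,7-bis(benzyloxy)-2-(4-methoxyphenyl)-4H-chromen-4-one, racemic about the axis | COc1ccc(-c2cc(=O)c3c(OCc4ccccc4)cc(OCc4ccccc4)c(-c4c(OCc5ccccc5)cc5oc(-c6ccc(OCc7ccccc7)cc6)cc(=O)c5c4O)c3o2)cc1 | intermediate
7 | 8-[5,7-dihydroxy-2-(4-hydroxyphenyl)-4-oxo-4H-chromen-6-yl]-5,7-dihydroxy-2-(4-methoxyphenyl)-4H-chromen-4-one | COc1ccc(-c2cc(=O)c3c(O)cc(O)c(-c4c(O)cc5oc(-c6ccc(O)cc6)cc(=O)c5c4O)c3o2)cc1 | target

**Step count**
Total steps: 4. Longest linear sequence: 3 (steps 2, 3, 4 or steps 1, 3, 4).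

**Steps most likely to fail, with fallbacks**

Step 3 is the riskiest. The C–H plumbation of 4 may be slow or give the aryl acetate, and the chelated 5-OH of 2 may exchange onto lead sluggishly or couple in part at C4a. The fallback sets out from 4 and installs the metal by prefunctionalisation instead of C–H plumbation. NIS (1.1 equiv) with catalytic CF3CO2H in MeCN at rt gives 5,7-bis(benzyloxy)-8-iodo-2-(4-methoxyphenyl)-4H-chromen-4-one F1. Hexabutylditin (Bu3Sn)2 with Pd(PPh3)4 (zerovalent palladium, 5 mol %) in toluene at 110 °C gives 5,7-bis(benzyloxy)-2-(4-methoxyphenyl)-8-(tributylstannyl)-4H-chromen-4-one F2. Tin-to-lead exchange of F2 with Pb(OAc)4 and Hg(OAc)2 (5 mol %) in CHCl3 at 40 °C then gives the aryllead triacetate regiospecifically. The fallback comes back to the route at 5, which is treated with 2 and pyridine as in step 3.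

Step 4 is next. Traces of lead carried over from step 3 can poison the palladium surface, and partial reduction of a chromone C2=C3 bond is possible on long exposure. The fallback sets out from 6 and replaces catalytic hydrogenolysis by stoichiometric, non-reductive Lewis-acid dealkylation: BCl3 (8 equiv) and pentamethylbenzene (12 equiv) in CH2Cl2 at −78 °C. This removes benzyl cations as benzylpentamethylbenzene and leaves the non-chelated aryl methyl ether alone. It comes back to the route at 7. New compounds on the way: none F0.

Step 1 is third. Stopping the benzylation cleanly at the 7,4'-diether can give mixtures of mono-, di- and tri-ethers. The fallback sets out from 1 and uses protect-all then selective deprotection. BnBr (4.5 equiv) and K2CO3 in DMF at 80 °C give 5,7-bis(benzyloxy)-2-[4-(benzyloxy)phenyl]-4H-chromen-4-one F3. BCl3 (1.05 equiv) in CH2Cl2 at −78 °C, chelated between the C4 carbonyl and O5, then cleaves only the 5-O-benzyl ether. The fallback comes back to the route at 2.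

**Further compounds**
F1 | step 3 | 5,7-bis(benzyloxy)-8-iodo-2-(4-methoxyphenyl)-4H-chromen-4-one | COc1ccc(-c2cc(=O)c3c(OCc4ccccc4)cc(OCc4ccccc4)c(I)c3o2)cc1
F2 | step 3 | 5,7-bis(benzyloxy)-2-(4-methoxyphenyl)-8-(tributylstannyl)-4H-chromen-4-one | COc1ccc(-c2cc(=O)c3c(OCc4ccccc4)cc(OCc4ccccc4)c([Sn](CCCC)(CCCC)CCCC)c3o2)cc1
F0 | step 4 | none | none
F3 | step 1 | 5,7-bis(benzyloxy)-2-[4-(benzyloxy)phenyl]-4H-chromen-4-one | O=c1cc(-c2ccc(OCc3ccccc3)cc2)oc2cc(OCc3ccccc3)cc(OCc3ccccc3)c12
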